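The runs were computed with made-up constants; scatter was added.

Divide, in each earlier run, the other capture product by the target at the last reading, then divide that by the charged ratio of second to first nucleophile.

in all of them: solid substrate 0.29 M

|  | first nucleophile | second nucleophile | remark | time |
|---|---|---|---|---|
| Monday's | 2.5 equiv | 0.60 equiv | run made earlier |  |
| Saturday's | 2.5 equiv | 0.90 equiv | run made earlier |  |
| Wednesday's | 5 equiv | 1.2 equiv | run made earlier |  |
| flask | 2.50 equiv | 1.20 equiv |  | 10 min |

- Monday's (time / min: other capture product / %, target / %, solid substrate / %): 0.667: 2.3, 2.9, 61.7; 1.00: 4.2, 5.4, 56.5; 2.00: 8.6, 16.7, 40.3; 3.00: 12.0, 26.8, 26.7; 5.00: 19.5, 48.4, 0; 8.00: 25.2, 66.2, 0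
- Saturday's (time / min: other capture product / %, target / %, solid substrate / %): 0.667: 3.3, 1.6, 61.8; 1.00: 5.6, 4.6, 54.7; 2.00: 11.6, 14.5, 40.2; 3.00: 15.9, 22.8, 26.9; 5.00: 24.4, 41.6, 0.2; 8.00: 33.1, 56.8, 0.4
- Wednesday's (time / min: other capture product / %, target / %, solid substrate / %): 1.50: 6.2, 10.5, 48.7; 3.00: 13.4, 26.0, 26.2; 5.00: 20.5, 46.7, 0.3; 6.00: 24.0, 55.4, 0; 8.00: 26.5, 64.5, 0

(each reading ± 0.5 percentage points)

- percentages count the solid substrate that a species holds: one side product counts as two
- solid, in amounts per volume of the solution: solid substrate
- the analysis behind the earlier runs scatters by 0.5 percentage points, standard deviation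
- candidate steps: second nucleophile <-> dormant form; first nucleophile + intermediate -> target; second nucleophile + intermediate -> other capture product; solid substrate <-> starting material; starting material + intermediate -> side product; starting material <-> intermediate
- at the start none of the solid substrate is in solution

1. ratio of other capture product to target at 15 s
2. ratio of other capture product to target at 1.5 min
3. ratio of other capture product to target at 10 min
4. which of other capture product and target there is more of at 10 min

Among the candidate steps, both nucleophiles capture one intermediate, made from the dissolved starting material: the first gives target, the second other capture product. So I try the charged ratio of second to first nucleophile as the measure of the split.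

At 8.00 min Monday's run gives 1.59, Saturday's 1.62 and Wednesday's 1.71. Take their mean, 1.64, as the selectivity factor: other capture product formed per target, so far, for each unit of charge ratio.

This flask's charge ratio is 0.480, so my ratio for 10 min is 0.787. That lies below one, so the target should lead.

Is one number enough? No. At 1.00 min Monday's run reads 3.24, about twice the late factor, and Saturday's reads 3.38. Wednesday's run, at the charge ratio of Monday's run, reads 2.46 at 1.50 min, and Monday's run itself falls to 1.59 at 8.00 min. For 1.5 min I therefore take 1.18. The early time 15 s lies before the earliest reading, so I carry back the factor of Monday's run at 1.00 min and take 1.56 there as my estimate.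

The forecast gave 2.7, 1.2 and 0.76 for the three times, with target ahead, holding that “Early selectivity is much higher, so the second nucleophile starts active and relaxes to its dormant form”.

The flask gives 1.89, 1.24 and 0.766, with target ahead: 54.2 % against 41.5 % of other capture product.

    second nucleophile ⇌ dormant form (K = 1.70, k = 0.0130 s⁻¹)
    first nucleophile + intermediate → target (k = 1.50 M⁻¹ s⁻¹)
    second nucleophile + intermediate → other capture product (k = 6.70 M⁻¹ s⁻¹)
    solid substrate ⇌ starting material, rate k4*(cs4 - [starting material]) while solid is left; crystals form when [starting material] > cs4 (solubility = 0.110 M, k = 0.0650 s⁻¹)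
    starting material + intermediate → side product (k = 0.00900 M⁻¹ s⁻¹)
    starting material ⇌ intermediate (K = 0.270, k = 0.00700 s⁻¹)

Put the flask's own ratio over its charge ratio: the factor is 1.60 at 10 min, beside the 1.64 read earlier. Now take the neighbouring flask, the same recipe with 4.20 equiv of first nucleophile. Its charge ratio is 0.286, so the factor gives 0.468, and the simulated neighbouring flask gives 0.480 at 10 min. In that neighbouring flask the other capture product ends at 31.1 % and the target at 64.8 %.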